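Ring atoms of the carbocycles are numbered as in the target: C1 is the quaternary carbinol carrying C7H2OBz, C2 the ketone, C3=C4 the alkene, C5 the free carbinol and C6 the benzoyloxy carbon. Pyranosides keep sugar numbering, written "sugar C" or O2, O3, O4, O6. Compound numbers refer to the list after the steps.

## Analysis of the target

Target 25 is a single cyclohex-3-en-1-one ring with an exocyclic CH2OBz group (C7) on C1. It has three contiguous stereocentres, C1 (R), C6 (S) and C5 (R), and their oxygens alternate in face: O on C1 is trans to O on C6, which is trans to O on C5. Four oxygens sit in three different states: two benzoates (on C6 and C7), a tertiary hydroxyl on C1 and a secondary allylic hydroxyl on C5. The sensitive elements are the gamma-hydroxy enone and the benzoates flanked by free hydroxyls: base invites acyl migration between O5, O6, O1 and O7 and elimination toward an aromatic ring. The main difficulties are the fully substituted, oxygenated C1 next to the ketone and the need to tell O5 from O6 although both are secondary and neighbouring. The strategy rests on the C1/C6/C5 triad: read with C2 as an anomeric carbon and C3 as sugar C6, these three oxygens are O2, O3 and O4 of a D-gluco pyranoside, and C7 is a one-carbon branch on sugar C2. A 2-C-branched glucoside therefore holds all seven carbons and all three stereocentres, and only the ring bond C2–C3 has to be made.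

## Retrosynthetic reasoning

25 to 24: the last bond cut is O5–Si. The C5 hydroxyl is freed at the very end because, once free, it sits next to the C6 benzoate. A silyl ether is the one group on O5 that can be removed without base in the presence of two benzoates and the enone.

24 to 22 (through 23): the enone is cut as a beta-elimination. The C3=C4 alkene comes from a sulfonate on C4 once the C2 carbinol has been oxidised to the ketone (23). The ring-forming step delivers the two oxygens on C2 and C4 in a 1,3-relation but with the carbonyl on C4, so the oxidation levels are swapped across the C3 methylene. C1 is quaternary, so the C2 ketone can enolise only toward C3 and the regiochemistry of the elimination is built in.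

22 to 20 to 19: the C4 sulfonate comes from diol 20, and 20 from hydroxy ketone 19 by reduction of the C4 carbonyl. The forward steps must reduce without beta-elimination of the C6 benzoate and must then tell the two secondary hydroxyls apart.

19 to 17 (key disconnection): the C2–C3 bond is cut as an aldol. The resulting 1,5-keto aldehyde (mercurated form 18) is the hydrated, ring-opened form of enol ether 17, a 6-deoxyhex-5-enopyranoside. This is the only ring bond whose cleavage turns C1, C6 and C5 into sugar C2, C3 and C4 of a gluco-configured pyranoside, with the C2 oxygen as the former ring oxygen and the C4 carbonyl oxygen introduced by hydration. One ring closure thus replaces any stereoselective construction of the three centres. The forward reaction must close a ring onto an aldehyde attached to a quaternary carbon while both benzoates and the silyl ether stay in place.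

17 to 16 to 14 to 13 to 12: the enol ether comes from primary iodide 16 by elimination, the iodide from the sugar C6 hydroxyl of diol 13, and the silyl ether is placed on O4 in between. Diol 13 comes from benzylidene acetal 12. The acetal is what separates O4 and O6 from O3 and the branch oxygen, which receive the two benzoates of the target in 12.

12 to 10 to 8 to 7: the two ester bonds are cut to triol 10, whose hydroxymethyl branch comes from the vinyl group of 8 by oxidative cleavage and reduction. O3 carries a temporary ether in 7 because an ester there would not survive the organometallic step. The ether is taken off before the alkene cleavage so that no electron-rich arene meets the oxidant.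

7 to 5 and 6: the branch C–C bond on sugar C2 is cut to ketone 5 and vinyl nucleophile 6. This addition creates the quaternary stereocentre (C1 of 25). The axial anomeric methoxy group of the alpha-glycoside is relied on to send the carbon nucleophile to the beta face, so the tertiary oxygen keeps the gluco orientation.

5 to 4 to 1 and 2: ketone 5 comes from alcohol 4 by oxidation, and 4 from the commercial 2,3-diol 1 by alkylation of O3 alone with 2, through chelate 3.

## Alternatives that were turned down

Alternative 1: The C4–C5 bond is cut, opening the ring to the acyclic (Z)-beta-iodo enone aldehyde A2.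
- Forward key step: CrCl2 (divalent chromium) with catalytic NiCl2 turns the C–I bond into an alkenylchromium species that adds to the C5 aldehyde (Nozaki–Hiyama–Kishi closure), giving A1, the 1-O-triethylsilyl ether of 25.
- For: the reaction is selective for aldehydes, needs no base and tolerates esters and the ketone. A1 is one desilylation from 25, so its end game is clearly shorter than the four steps that follow the key step here.
- Against: C5 is created in the ring closure under the influence of the C6 benzoate alone, and nothing in A2 secures the 5,6-trans result. A2 has to be assembled in an open chain with a tertiary silyloxy ketone centre and an epimerisable alpha-benzoyloxy aldehyde. Its beta-iodo enone is a reactive addition–elimination acceptor whose Z geometry, needed for closure, can be lost.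
- Comparison: the chosen route takes all three centres from the chiral pool and its only new centre is later destroyed; it pays for this with length.

Alternative 2: The C5–O and C6–O bonds are cut back to the achiral dienol A4.
- Forward key step: Hf(OtBu)4 with a chiral bishydroxamic acid and cumene hydroperoxide binds the tertiary hydroxyl and delivers oxygen to one of the two enantiotopic alkenes, giving the syn epoxide A3.
- For: it is catalytic and asymmetric, A4 is a few steps from a Birch reduction, and C1, C5 and C6 are fixed in one operation. On step count up to the key step it is far stronger.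
- Against: A3 is still far from the target. The epoxide must be opened by a benzoate oxygen at C6, the carbon next to the quaternary centre, with inversion, although C5 is the easier position to attack. The C2=C3 alkene and the C4 methylene must then become the C2 ketone and the C3=C4 alkene, an allylic oxidation with transposition on a substrate with free hydroxyls. A4 and A3 are doubly or singly allylic tertiary carbinols that aromatise readily under acid. The enantiotopic selection rests entirely on the catalyst.
- Comparison: the chosen route offers regiochemical and stereochemical relationships fixed by the sugar skeleton in place of these three open selectivity questions.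

Alternative 3: The C2–O and C5–O bonds are cut, through endoperoxide A5, back to the 5,6-trans-dioxygenated diene A6.
- Forward key step: singlet oxygen adds across C2 and C5 on the face of the C1 hydroxyl, anti to the C6 benzoate, giving A5. A base-induced Kornblum–DeLaMare fragmentation of A5 would then give 25 directly.
- For: the gamma-hydroxy enone and the C5 configuration arise in two steps without protecting groups. After its key step this is the shortest of all the routes.
- Against: the fragmentation must remove the bridgehead hydrogen on C2, next to the quaternary carbon, and not the one on C5, which is next to the benzoate-bearing carbon and is the more acidic and more accessible. Removal at C5 would put the carbonyl on C5, and the structure offers no control. A6 is one elimination away from an aromatic ring and must be made as a single enantiomer. The base of the fragmentation also threatens the benzoates.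
- Comparison: in the chosen route the carbonyl position is dictated by the only enolisable methylene; the price is a longer linear sequence.

Key step: step 11

## Route

Assumption: 1 is bought as a catalogue compound, and the carbinol centres formed in steps 11 (C2) and 12 (C4) are drawn as the expected major epimers; both become trigonal in step 14, so their epimers could be carried through the same steps.

Step 1
Reactants: 1 methyl 4,6-O-benzylidene-α-D-glucopyranoside; 2 4-methoxybenzyl chloride
Product: 4 methyl 4,6-O-benzylidene-3-O-(4-methoxybenzyl)-α-D-glucopyranoside, via copper 2,3-dialkoxide chelate 3 (not isolated)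
Conditions: NaH (2.1 equiv), THF, 0 °C to rt; CuCl2 (1.0 equiv), rt; then 2 (1.5 equiv), Bu4NI (cat.), rt to 50 °C
Reagents that add atoms: 4-methoxybenzyl chloride (2), COc1ccc(CCl)cc1
Why: Regioselective Williamson alkylation of a vicinal diol through its chelate with divalent copper: in 3 the O2 alkoxide, the more acidic one next to the anomeric centre, is held more firmly by the metal, so the benzylic halide should be taken up by O3. No stereocentre is touched.

Step 2
Reactants: 4 methyl 4,6-O-benzylidene-3-O-(4-methoxybenzyl)-α-D-glucopyranoside
Product: 5 methyl 4,6-O-benzylidene-3-O-(4-methoxybenzyl)-α-D-arabino-hexopyranosid-2-ulose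
Conditions: Dess–Martin periodinane, CH2Cl2, rt
Reagents that add atoms: none
Why: Dess–Martin oxidation of the only free hydroxyl; the neutral, base-free medium should avoid enolisation toward sugar C3 and beta-elimination of O4. The ketone hydrates easily and is dried azeotropically before step 3.

Step 3
Reactants: 5 methyl 4,6-O-benzylidene-3-O-(4-methoxybenzyl)-α-D-arabino-hexopyranosid-2-ulose; 6 vinylmagnesium bromide
Product: 7 methyl 4,6-O-benzylidene-3-O-(4-methoxybenzyl)-2-C-vinyl-α-D-glucopyranoside
Conditions: 6 (1.5 equiv), THF, −78 to −20 °C
Reagents that add atoms: vinylmagnesium bromide (6), C=C[Mg]Br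
Why: Grignard 1,2-addition to the ketone. The axial anomeric methoxy group shields the alpha face and disfavours equatorial approach, so the vinyl group should enter axially from the beta face and leave the new tertiary hydroxyl equatorial (gluco, trans to O3); this sets the quaternary centre that becomes C1 of 25.

Step 4
Reactants: 7 methyl 4,6-O-benzylidene-3-O-(4-methoxybenzyl)-2-C-vinyl-α-D-glucopyranoside
Product: 8 methyl 4,6-O-benzylidene-2-C-vinyl-α-D-glucopyranoside
Conditions: DDQ, CH2Cl2/pH 7 buffer (10:1), 0 °C to rt
Reagents that add atoms: none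
Why: Oxidative cleavage of the 4-methoxybenzyl ether by DDQ (hydride abstraction at the electron-rich benzylic carbon, then hydrolysis); the benzylidene acetal and the vinyl group are not electron-rich enough to react. Removal at this point keeps the anisyl ring away from ozone in step 5.

Step 5
Reactants: 8 methyl 4,6-O-benzylidene-2-C-vinyl-α-D-glucopyranoside
Product: 10 methyl 4,6-O-benzylidene-2-C-(hydroxymethyl)-α-D-glucopyranoside, via 2-C-formyl glucoside 9 (not isolated)
Conditions: O3, CH2Cl2/MeOH (1:1), −78 °C; then NaBH4, −78 to 0 °C
Reagents that add atoms: ozone, [O-][O+]=O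
Why: Ozonolysis with reductive work-up; the terminal alkene reacts far faster with ozone than the acetal C–H, and reduction in the same flask turns alpha-hydroxy aldehyde 9 into the primary alcohol before it can fragment. The quaternary centre carries no hydrogen and cannot epimerise.

Step 6
Reactants: 10 methyl 4,6-O-benzylidene-2-C-(hydroxymethyl)-α-D-glucopyranoside; 11 benzoyl chloride
Product: 12 methyl 3-O-benzoyl-2-C-(benzoyloxymethyl)-4,6-O-benzylidene-α-D-glucopyranoside
Conditions: 11 (2.5 equiv), pyridine, DMAP (cat.), CH2Cl2, 0 °C to rt
Reagents that add atoms: benzoyl chloride (11), O=C(Cl)c1ccccc1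
Why: DMAP-catalysed acylation of the primary and the secondary hydroxyl; the tertiary hydroxyl, flanked by three substituted carbons, should stay free. Both benzoates of the target are then in place.

Step 7
Reactants: 12 methyl 3-O-benzoyl-2-C-(benzoyloxymethyl)-4,6-O-benzylidene-α-D-glucopyranoside
Product: 13 methyl 3-O-benzoyl-2-C-(benzoyloxymethyl)-α-D-glucopyranoside
Conditions: H2 (1 atm), Pd(OH)2/C, EtOAc/MeOH, rt
Reagents that add atoms: none
Why: Hydrogenolysis of the two benzylic C–O bonds of the acetal frees O4 and O6; benzoates, the methyl glycoside and the tertiary alcohol are inert. The neutral medium should keep the O3 benzoate from moving to O4.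

Step 8
Reactants: 13 methyl 3-O-benzoyl-2-C-(benzoyloxymethyl)-α-D-glucopyranoside
Product: 14 methyl 3-O-benzoyl-2-C-(benzoyloxymethyl)-6-deoxy-6-iodo-α-D-glucopyranoside
Conditions: PPh3, I2, imidazole, THF, 0 °C to rt
Reagents that add atoms: iodine, II
Why: Garegg–Samuelsson iodination (Appel type): only the primary hydroxyl should form an alkoxyphosphonium ion that iodide displaces by SN2 at this temperature, leaving the secondary O4–H and the tertiary O2–H.

Step 9
Reactants: 14 methyl 3-O-benzoyl-2-C-(benzoyloxymethyl)-6-deoxy-6-iodo-α-D-glucopyranoside; 15 tert-butyldimethylsilyl trifluoromethanesulfonate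
Product: 16 methyl 3-O-benzoyl-2-C-(benzoyloxymethyl)-4-O-(tert-butyldimethylsilyl)-6-deoxy-6-iodo-α-D-glucopyranoside
Conditions: 15 (1.2 equiv), 2,6-lutidine, CH2Cl2, −78 to −20 °C
Reagents that add atoms: tert-butyldimethylsilyl trifluoromethanesulfonate (15), CC(C)(C)[Si](C)(C)OS(=O)(=O)C(F)(F)F
Why: Silylation with a silyl triflate and a hindered base; with a small excess at low temperature the secondary hydroxyl should react well before the crowded tertiary one. O4 is thereby marked for the final deprotection.

Step 10
Reactants: 16 methyl 3-O-benzoyl-2-C-(benzoyloxymethyl)-4-O-(tert-butyldimethylsilyl)-6-deoxy-6-iodo-α-D-glucopyranoside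
Product: 17 methyl 3-O-benzoyl-2-C-(benzoyloxymethyl)-4-O-(tert-butyldimethylsilyl)-6-deoxy-α-D-xylo-hex-5-enopyranoside
Conditions: DBU, THF, reflux
Reagents that add atoms: none
Why: E2 dehydroiodination with an amidine base; H-5 is the only beta-hydrogen, so the exocyclic enol ether is the only alkene that can form. Benzoates and the silyl ether tolerate the non-nucleophilic base.

Step 11
Reactants: 17 methyl 3-O-benzoyl-2-C-(benzoyloxymethyl)-4-O-(tert-butyldimethylsilyl)-6-deoxy-α-D-xylo-hex-5-enopyranoside
Product: 19 [(1S,2S,5S,6S)-6-(benzoyloxy)-5-(tert-butyldimethylsilyloxy)-1,2-dihydroxy-4-oxocyclohexyl]methyl benzoate, via open-chain mercurio keto aldehyde 18 (not isolated)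
Conditions: Hg(OCOCF3)2 (10 mol %), acetone/H2O (2:1), rt
Reagents that add atoms: water, O
Why: In this Ferrier carbocyclisation the divalent mercury salt adds to the enol ether at sugar C6 and water at sugar C5; the hemiketal opens the pyranose, methanol leaves the anomeric carbon, and the alpha-mercurio ketone with a free aldehyde (18) results. Its mercury enolate then attacks the aldehyde, forming the C2–C3 bond of the carbocycle and returning the mercury salt, so a catalytic amount should suffice. The closest known reaction type is the mercury-mediated conversion of 6-deoxyhex-5-enopyranosides into hydroxycyclohexanones. The six-membered ring closes in the 6-(enolendo)-exo-trig mode. The only new stereocentre is C2: a chair-like transition state that keeps the gluco arrangement on C1, C6 and C5 should place the new hydroxyl axial, cis to the C1 hydroxyl and trans to the C6 benzoate, and since C2 becomes the ketone in step 14 either epimer is usable. The step needs the aldol to be faster than loss of benzoate from C6 (the product is a beta-acyloxy ketone) and the three existing centres to stay fixed: the medium is near neutral and base-free, the aldehyde sits on a quaternary carbon and cannot enolise, and the enolate is fixed at C3 by the mercury. Benzoates and the silyl ether tolerate aqueous acetone.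

Step 12
Reactants: 19 [(1S,2S,5S,6S)-6-(benzoyloxy)-5-(tert-butyldimethylsilyloxy)-1,2-dihydroxy-4-oxocyclohexyl]methyl benzoate
Product: 20 [(1S,2S,4S,5R,6S)-6-(benzoyloxy)-5-(tert-butyldimethylsilyloxy)-1,2,4-trihydroxycyclohexyl]methyl benzoate
Conditions: Me4NBH(OAc)3, MeCN/AcOH (1:1), −20 °C
Reagents that add atoms: none
Why: Hydroxyl-directed (Evans–Saksena) reduction: the axial C2 hydroxyl exchanges onto boron and delivers hydride to the same face of the C4 carbonyl, which should give the 2,4-anti diol with the new C4 hydroxyl equatorial. The weakly acidic medium should not trigger beta-elimination of the C6 benzoate, and the C4 configuration is lost again in step 14.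

Step 13
Reactants: 20 [(1S,2S,4S,5R,6S)-6-(benzoyloxy)-5-(tert-butyldimethylsilyloxy)-1,2,4-trihydroxycyclohexyl]methyl benzoate; 21 methanesulfonyl chloride
Product: 22 [(1S,2S,4S,5S,6S)-6-(benzoyloxy)-5-(tert-butyldimethylsilyloxy)-1,2-dihydroxy-4-(methylsulfonyloxy)cyclohexyl]methyl benzoate
Conditions: 21 (1.1 equiv), pyridine, CH2Cl2, −20 to 0 °C
Reagents that add atoms: methanesulfonyl chloride (21), CS(=O)(=O)Cl
Why: Site-selective sulfonylation: the C4 hydroxyl is equatorial with a CH2 neighbour, whereas the C2 hydroxyl is axial and next to the fully substituted C1, and the tertiary C1 hydroxyl is inert. Direct sulfonylation in pyridine, without a sulfene, should therefore pick C4.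

Step 14
Reactants: 22 [(1S,2S,4S,5S,6S)-6-(benzoyloxy)-5-(tert-butyldimethylsilyloxy)-1,2-dihydroxy-4-(methylsulfonyloxy)cyclohexyl]methyl benzoate
Product: 24 [(1R,5R,6S)-6-(benzoyloxy)-5-(tert-butyldimethylsilyloxy)-1-hydroxy-2-oxocyclohex-3-en-1-yl]methyl benzoate, via beta-mesyloxy ketone 23 (not isolated)
Conditions: IBX, DMSO, rt; then Et3N, CH2Cl2, 0 °C
Reagents that add atoms: none
Why: IBX oxidises the remaining secondary alcohol without cleaving the C1–C2 glycol, and beta-mesyloxy ketone 23 then loses methanesulfonate by E1cB. C1 is quaternary, so enolisation is possible only toward C3 and the C3=C4 enone is the only outcome; brief contact with a tertiary amine at 0 °C should leave the gamma-hydrogen and the benzoates alone.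

Step 15
Reactants: 24 [(1R,5R,6S)-6-(benzoyloxy)-5-(tert-butyldimethylsilyloxy)-1-hydroxy-2-oxocyclohex-3-en-1-yl]methyl benzoate
Product: 25 [(1R,5R,6S)-6-(benzoyloxy)-1,5-dihydroxy-2-oxocyclohex-3-en-1-yl]methyl benzoate
Conditions: HF·pyridine, THF/pyridine, 0 °C to rt
Reagents that add atoms: none
Why: Fluoride-driven cleavage of the silyl ether under weakly acidic conditions, chosen over basic fluoride so that the C6 benzoate should not migrate to the freed C5 hydroxyl and the gamma-hydroxy enone does not meet base.

## Compound list

1 | methyl 4,6-O-[(R)-benzylidene]-α-D-glucopyranoside | CO[C@H]1O[C@@H]2CO[C@@H](c3ccccc3)O[C@H]2[C@H](O)[C@H]1O | starting material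
2 | 4-methoxybenzyl chloride | COc1ccc(CCl)cc1 | starting material
3 | chelate of divalent copper with the 2,3-dialkoxide of 1 (not isolated) | CO[C@H]1O[C@@H]2CO[C@@H](c3ccccc3)O[C@H]2[C@H]([O-])[C@H]1[O-].[Cu+2] | intermediate
4 | methyl 4,6-O-benzylidene-3-O-(4-methoxybenzyl)-α-D-glucopyranoside | CO[C@H]1O[C@@H]2CO[C@@H](c3ccccc3)O[C@H]2[C@H](OCc4ccc(OC)cc4)[C@H]1O | intermediate
5 | methyl 4,6-O-benzylidene-3-O-(4-methoxybenzyl)-α-D-arabino-hexopyranosid-2-ulose | CO[C@H]1O[C@@H]2CO[C@@H](c3ccccc3)O[C@H]2[C@H](OCc4ccc(OC)cc4)C1=O | intermediate
6 | vinylmagnesium bromide | C=C[Mg]Br | starting material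
7 | methyl 4,6-O-benzylidene-3-O-(4-methoxybenzyl)-2-C-vinyl-α-D-glucopyranoside | CO[C@H]1O[C@@H]2CO[C@@H](c3ccccc3)O[C@H]2[C@H](OCc4ccc(OC)cc4)[C@]1(O)C=C | intermediate
8 | methyl 4,6-O-benzylidene-2-C-vinyl-α-D-glucopyranoside | CO[C@H]1O[C@@H]2CO[C@@H](c3ccccc3)O[C@H]2[C@H](O)[C@]1(O)C=C | intermediate
9 | methyl 4,6-O-benzylidene-2-C-formyl-α-D-glucopyranoside (not isolated) | CO[C@H]1O[C@@H]2CO[C@@H](c3ccccc3)O[C@H]2[C@H](O)[C@]1(O)C=O | intermediate
10 | methyl 4,6-O-benzylidene-2-C-(hydroxymethyl)-α-D-glucopyranoside | CO[C@H]1O[C@@H]2CO[C@@H](c3ccccc3)O[C@H]2[C@H](O)[C@]1(O)CO | intermediate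
11 | benzoyl chloride | O=C(Cl)c1ccccc1 | starting material
12 | methyl 3-O-benzoyl-2-C-(benzoyloxymethyl)-4,6-O-benzylidene-α-D-glucopyranoside | CO[C@H]1O[C@@H]2CO[C@@H](c3ccccc3)O[C@H]2[C@H](OC(=O)c4ccccc4)[C@]1(O)COC(=O)c1ccccc1 | intermediate
13 | methyl 3-O-benzoyl-2-C-(benzoyloxymethyl)-α-D-glucopyranoside | CO[C@H]1O[C@H](CO)[C@@H](O)[C@H](OC(=O)c2ccccc2)[C@]1(O)COC(=O)c1ccccc1 | intermediate
14 | methyl 3-O-benzoyl-2-C-(benzoyloxymethyl)-6-deoxy-6-iodo-α-D-glucopyranoside | CO[C@H]1O[C@H](CI)[C@@H](O)[C@H](OC(=O)c2ccccc2)[C@]1(O)COC(=O)c1ccccc1 | intermediate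
15 | tert-butyldimethylsilyl trifluoromethanesulfonate | CC(C)(C)[Si](C)(C)OS(=O)(=O)C(F)(F)F | starting material
16 | methyl 3-O-benzoyl-2-C-(benzoyloxymethyl)-4-O-(tert-butyldimethylsilyl)-6-deoxy-6-iodo-α-D-glucopyranoside | CO[C@H]1O[C@H](CI)[C@@H](O[Si](C)(C)C(C)(C)C)[C@H](OC(=O)c2ccccc2)[C@]1(O)COC(=O)c1ccccc1 | intermediate
17 | methyl 3-O-benzoyl-2-C-(benzoyloxymethyl)-4-O-(tert-butyldimethylsilyl)-6-deoxy-α-D-xylo-hex-5-enopyranoside | CO[C@H]1OC(=C)[C@@H](O[Si](C)(C)C(C)(C)C)[C@H](OC(=O)c2ccccc2)[C@]1(O)COC(=O)c1ccccc1 | intermediate
18 | open-chain 6-(trifluoroacetoxymercurio) 5-keto aldehyde derived from 17, sugar C2 to C4 unchanged (not isolated) | O=C[C@@](O)(COC(=O)c1ccccc1)[C@@H](OC(=O)c1ccccc1)[C@H](O[Si](C)(C)C(C)(C)C)C(=O)C[Hg]OC(=O)C(F)(F)F | intermediate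
19 | [(1S,2S,5S,6S)-6-(benzoyloxy)-5-(tert-butyldimethylsilyloxy)-1,2-dihydroxy-4-oxocyclohexyl]methyl benzoate (2-OH cis to 1-OH) | O=C1C[C@H](O)[C@@](O)(COC(=O)c2ccccc2)[C@@H](OC(=O)c2ccccc2)[C@@H]1O[Si](C)(C)C(C)(C)C | intermediate
20 | [(1S,2S,4S,5R,6S)-6-(benzoyloxy)-5-(tert-butyldimethylsilyloxy)-1,2,4-trihydroxycyclohexyl]methyl benzoate (4-OH trans to 2-OH and to the 5-silyloxy group) | O[C@H]1C[C@H](O)[C@@](O)(COC(=O)c2ccccc2)[C@@H](OC(=O)c2ccccc2)[C@@H]1O[Si](C)(C)C(C)(C)C | intermediate
21 | methanesulfonyl chloride | CS(=O)(=O)Cl | starting material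
22 | [(1S,2S,4S,5S,6S)-6-(benzoyloxy)-5-(tert-butyldimethylsilyloxy)-1,2-dihydroxy-4-(methylsulfonyloxy)cyclohexyl]methyl benzoate | CS(=O)(=O)O[C@H]1C[C@H](O)[C@@](O)(COC(=O)c2ccccc2)[C@@H](OC(=O)c2ccccc2)[C@@H]1O[Si](C)(C)C(C)(C)C | intermediate
23 | [(1R,4S,5S,6S)-6-(benzoyloxy)-5-(tert-butyldimethylsilyloxy)-1-hydroxy-4-(methylsulfonyloxy)-2-oxocyclohexyl]methyl benzoate (not isolated) | CS(=O)(=O)O[C@H]1CC(=O)[C@@](O)(COC(=O)c2ccccc2)[C@@H](OC(=O)c2ccccc2)[C@@H]1O[Si](C)(C)C(C)(C)C | intermediate
24 | [(1R,5R,6S)-6-(benzoyloxy)-5-(tert-butyldimethylsilyloxy)-1-hydroxy-2-oxocyclohex-3-en-1-yl]methyl benzoate | O=C(OC[C@]1(O)C(=O)C=C[C@@H](O[Si](C)(C)C(C)(C)C)[C@@H]1OC(=O)c1ccccc1)c1ccccc1 | intermediate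
25 | [(1R,5R,6S)-6-(benzoyloxy)-1,5-dihydroxy-2-oxocyclohex-3-en-1-yl]methyl benzoate | O=C(OC[C@]1(O)C(=O)C=C[C@@H](O)[C@@H]1OC(=O)c1ccccc1)c1ccccc1 | target

## Step count and least certain steps

Total step count: 15. Longest linear sequence: 15 steps, from 1 to 25.

Step 11 (key step). The enolate carbon has to reach an aldehyde on a fully substituted carbon. The closure may therefore lag behind loss of the C6 benzoate from the newly formed beta-acyloxy ketone, or the reaction may stall at the open-chain stage. Fallback: set out from 17 and separate hydrolysis from ring closure. Dilute acid (PPTS in wet acetone, rt) should hydrolyse enol ether and glycoside to the open-chain 3-O-benzoyl-2-C-(benzoyloxymethyl)-4-O-(tert-butyldimethylsilyl)-6-deoxy-D-xylo-hexos-5-ulose F1. The same C2–C3 bond is then closed by an amine-catalysed intramolecular aldol through the enamine of the methyl ketone (pyrrolidine/AcOH in THF, or L-proline in DMSO), which returns to the route at 19.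

Step 13. Site selection between the two secondary hydroxyls may be poor, or both may be sulfonylated, because the argument rests only on the axial, neopentyl-like environment of the C2 hydroxyl.

Step 1. Regiocontrol may be incomplete (alkylation at O2 or at both oxygens), or the alkylation of the chelate may be slow. Fallback: set out from 1 and block O2 first. Selective acylation of the more acidic O2–H (1-benzoylimidazole, CH2Cl2, reflux) gives methyl 2-O-benzoyl-4,6-O-benzylidene-α-D-glucopyranoside F2. Acid-catalysed etherification of O3 (4-methoxybenzyl trichloroacetimidate, cat. La(OTf)3, toluene), which avoids acyl migration, gives methyl 2-O-benzoyl-4,6-O-benzylidene-3-O-(4-methoxybenzyl)-α-D-glucopyranoside F3. Zemplén transesterification (NaOMe, MeOH) returns to the route at 4.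

Step 5. Ozone may also attack the benzylidene acetal C–H (over-oxidation), or the alpha-hydroxy aldehyde may lose its formyl group before it is reduced. Fallback: set out from 5 and introduce the branch as a masked hydroxymethyl group without any alkene cleavage. Addition of (isopropoxydimethylsilyl)methylmagnesium chloride, expected on the beta face as in step 3, gives methyl 4,6-O-benzylidene-2-C-[(isopropoxydimethylsilyl)methyl]-3-O-(4-methoxybenzyl)-α-D-glucopyranoside F4. Tamao oxidation (H2O2, KF, KHCO3, THF/MeOH) gives methyl 4,6-O-benzylidene-2-C-(hydroxymethyl)-3-O-(4-methoxybenzyl)-α-D-glucopyranoside F5. Removal of the ether with DDQ in wet CH2Cl2 returns to the route at 10.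

## Further compounds

F1 | step 11 | 3-O-benzoyl-2-C-(benzoyloxymethyl)-4-O-(tert-butyldimethylsilyl)-6-deoxy-D-xylo-hexos-5-ulose (open chain) | O=C[C@@](O)(COC(=O)c1ccccc1)[C@@H](OC(=O)c1ccccc1)[C@H](O[Si](C)(C)C(C)(C)C)C(C)=O
F2 | step 1 | methyl 2-O-benzoyl-4,6-O-benzylidene-α-D-glucopyranoside | CO[C@H]1O[C@@H]2CO[C@@H](c3ccccc3)O[C@H]2[C@H](O)[C@H]1OC(=O)c1ccccc1
F3 | step 1 | methyl 2-O-benzoyl-4,6-O-benzylidene-3-O-(4-methoxybenzyl)-α-D-glucopyranoside | CO[C@H]1O[C@@H]2CO[C@@H](c3ccccc3)O[C@H]2[C@H](OCc4ccc(OC)cc4)[C@H]1OC(=O)c1ccccc1
F4 | step 5 | methyl 4,6-O-benzylidene-2-C-[(isopropoxydimethylsilyl)methyl]-3-O-(4-methoxybenzyl)-α-D-glucopyranoside | CO[C@H]1O[C@@H]2CO[C@@H](c3ccccc3)O[C@H]2[C@H](OCc4ccc(OC)cc4)[C@]1(O)C[Si](C)(C)OC(C)C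
F5 | step 5 | methyl 4,6-O-benzylidene-2-C-(hydroxymethyl)-3-O-(4-methoxybenzyl)-α-D-glucopyranoside | CO[C@H]1O[C@@H]2CO[C@@H](c3ccccc3)O[C@H]2[C@H](OCc4ccc(OC)cc4)[C@]1(O)CO
A1 | alternative 1 | 1-O-triethylsilyl ether of 25 | O=C(OC[C@@]1(O[Si](CC)(CC)CC)[C@@H](OC(=O)c2ccccc2)[C@H](O)C=CC1=O)c1ccccc1
A2 | alternative 1 | open-chain (Z)-beta-iodo enone aldehyde, the ring-opened form of A1 at C4–C5, configured as 25 at C1 and C6 | O=C[C@H](OC(=O)c1ccccc1)[C@@](COC(=O)c1ccccc1)(O[Si](CC)(CC)CC)C(=O)/C=C\I
A3 | alternative 2 | 5,6-epoxide of A4, syn to the C1 hydroxyl | O=C(OC[C@@]1(O)[C@@H]2O[C@@H]2CC=C1)c1ccccc1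
A4 | alternative 2 | (1-hydroxycyclohexa-2,5-dien-1-yl)methyl benzoate | O=C(OCC1(O)C=CCC=C1)c1ccccc1
A5 | alternative 3 | C2,C5-endoperoxide of A6, syn to the C1 hydroxyl | O=C(OC[C@@]1(O)[C@@H](OC(=O)c2ccccc2)[C@@H]2OO[C@H]1C=C2)c1ccccc1
A6 | alternative 3 | [6-(benzoyloxy)-1-hydroxycyclohexa-2,4-dien-1-yl]methyl benzoate, C1 and C6 oxygens trans, configured as 25 | O=C(OC[C@@]1(O)[C@@H](OC(=O)c2ccccc2)C=CC=C1)c1ccccc1
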